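**Plan**

- Cuts, in retrosynthetic order: the three O-allyl groups; ring C at O1–C2 and at the C3–OH bond (oxidative cyclisation of a 2'-hydroxychalcone); the chalcone Cα–Cβ bond (aldol, releasing ring B as an aldehyde); C4–C4a (ortho-formylation, then methyl addition); last, ring A at C7–C8, C4a–C8a and C6–C7.
- Enabling feature: ring A is a phloroglucinol with oxygens on C5, C7 and C8a and the prenylated carbon C8 between O7 and O8a. This 2-alkylresorcinol with a third meta oxygen is the pattern a 2-alkoxyvinylketene (from a 3-alkoxycyclobutenone) and a siloxyalkyne assemble, each oxygen arriving differently substituted.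
- Forward order: ring A is built first (free OH at C7, silyl on O8a, allyl on O5). O7 is then allylated and O8a unmasked to direct acylation to C4a. Ring B is joined by Claisen–Schmidt condensation, ring C closes last, and one palladium-mediated deallylation ends the route.
- Stereochemistry: the target has no stereocentre and no stereogenic double bond. The racemic centres of three transient intermediates and the E-enone of the chalcone are erased on the way.

Key step: step 4

Remark: allyl is used for every phenol protection because it is removed under neutral conditions, which the two ortho-prenyl phenols require. Racemic intermediates are drawn without descriptors, except the trans-dihydroflavonol, which is drawn as one enantiomer of the racemate.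

**Route**

Step 1
Reactants: 1 3-ethoxycyclobut-2-en-1-one
Product: 2 3-(allyloxy)cyclobut-2-en-1-one
Conditions: allyl alcohol (excess, as solvent), PPTS (5 mol %), 40 °C, ethanol stripped under reduced pressure
Reagents that add atoms: allyl alcohol, C=CCO
Why: Acid-catalysed transetherification of a vinylogous ester (allyl alcohol adds to C3 of the O-protonated enone and ethanol leaves, the same addition–elimination by which aqueous acid hydrolyses 1) should be driven to 2 by the excess alcohol and the removal of ethanol.

Step 2
Reactants: 3 ethynylmagnesium bromide; 4 prenyl bromide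
Product: 5 5-methylhex-4-en-1-yne
Conditions: CuCl (5 mol %), THF, 0 °C to rt, 3 in excess (1.5 equiv); fractional distillation
Reagents that add atoms: none
Why: Copper-catalysed coupling of an alkynyl Grignard reagent with an allylic bromide should occur at the unhindered primary carbon of the prenyl unit (SN2, not SN2′ at the tertiary carbon) to give the skipped enyne, and the excess of 3 suppresses double alkylation of acetylene.

Step 3
Reactants: 5 5-methylhex-4-en-1-yne
Product: 8 triisopropyl[(5-methylhex-4-en-1-yn-1-yl)oxy]silane, via lithium acetylide 6 (not isolated), via lithium ynolate 7 (not isolated)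
Conditions: n-BuLi, THF, −78 °C; then LiOOt-Bu (from t-BuOOH and LiN(SiMe3)2, THF, −78 °C), −78 to 0 °C; then i-Pr3SiOTf, −78 to 0 °C
Reagents that add atoms: tert-butyl hydroperoxide, CC(C)(C)OO; triisopropylsilyl trifluoromethanesulfonate, CC(C)[Si](OS(=O)(=O)C(F)(F)F)(C(C)C)C(C)C
Why: Julia oxidation of a lithium acetylide with lithium tert-butyl peroxide (attack of the acetylide carbon on the peroxide oxygen with loss of tert-butoxide) gives the lithium ynolate, which the hindered silyl triflate traps on oxygen, while the nucleophilic peroxide leaves the trisubstituted alkene alone and the terminal C–H is removed at −78 °C before the doubly activated CH2.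

Step 4
Reactants: 2 3-(allyloxy)cyclobut-2-en-1-one; 8 triisopropyl[(5-methylhex-4-en-1-yn-1-yl)oxy]silane
Product: 13 5-(allyloxy)-2-prenyl-3-(triisopropylsilyloxy)phenol, via vinylketene 9 (not isolated), via vinylcyclobutenone 10 (not isolated), via dienylketene 11 (not isolated), via cyclohexadienone 12 (not isolated)
Conditions: toluene (0.4 M), 8 (1.2 equiv), 80 °C then 110 °C, sealed tube
Reagents that add atoms: none
Why: Four-electron conrotatory opening of 2 gives the 2-alkoxyvinylketene 9, whose ketene carbon is attacked by the prenyl-bearing β-carbon of the siloxyalkyne in a [2+2] cycloaddition that forms C7–C8 and C4a–C8a and gives the 4-vinyl-3-siloxycyclobutenone 10. Reversible four-electron opening of 10 gives the dienylketene 11, and ring A closes by a thermal six-electron disrotatory electrocyclisation (six-membered carbocycle, C6–C7 bond) to the cyclohexa-2,4-dienone 12, which tautomerises to phenol 13. The closest known reaction type is the Danheiser benzannulation of a cyclobutenone with a trialkylsilyloxyalkyne, the established route to resorcinol monosilyl ethers. No stereocentre is formed. The required regiochemistry (prenyl between the new hydroxyl and the siloxy group, the alkoxy group meta to both) follows from the polarity match of ketene and ynol ether and from the alkoxy group sitting on C3 of the cyclobutenone, and the bulky triisopropylsilyl group prevents silyl migration so that the three oxygens stay distinct. At 80–110 °C neither the allyl enol ether of 2 nor the aryl allyl ether of 13 should undergo a [3,3] shift, and the slight excess of the ketenophilic alkyne keeps the vinylketene from acylating the product phenol.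

Step 5
Reactants: 13 5-(allyloxy)-2-prenyl-3-(triisopropylsilyloxy)phenol
Product: 14 [3,5-bis(allyloxy)-2-prenylphenoxy]triisopropylsilane
Conditions: allyl bromide, K2CO3, acetone, 50 °C
Reagents that add atoms: allyl bromide, C=CCBr
Why: Williamson etherification of the only free phenol (O7) should be clean because the hindered aryl triisopropylsilyl ether withstands K2CO3 in acetone and cannot migrate to a meta oxygen.

Step 6
Reactants: 14 [3,5-bis(allyloxy)-2-prenylphenoxy]triisopropylsilane
Product: 15 3,5-bis(allyloxy)-2-prenylphenol
Conditions: Bu4NF, AcOH (1 equiv each), THF, 0 °C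
Reagents that add atoms: none
Why: Fluoride-mediated desilylation of the aryl silyl ether, driven by the Si–F bond and buffered with acetic acid so that the electron-rich phenoxide is not left exposed, should unmask the C8a hydroxyl while the allyl ethers and the prenyl group are inert.

Step 7
Reactants: 15 3,5-bis(allyloxy)-2-prenylphenol
Product: 17 4,6-bis(allyloxy)-2-hydroxy-3-prenylbenzaldehyde, via hydroxymethylphenol 16 (not isolated)
Conditions: MgCl2, Et3N, (CH2O)n, THF, 65 °C; cold 1 M HCl work-up
Reagents that add atoms: paraformaldehyde (as formaldehyde), C=O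
Why: In the Casnati–Skattebøl ortho-formylation the magnesium phenoxide delivers coordinated formaldehyde only to an ortho carbon and the benzylic alkoxide of 16 passes hydride to a second formaldehyde, so the single free ortho position C4a is formylated and C6 (para to the hydroxyl) is untouched, under conditions too mild to cyclise the ortho-prenyl phenol.

Step 8
Reactants: 17 4,6-bis(allyloxy)-2-hydroxy-3-prenylbenzaldehyde
Product: 18 3,5-bis(allyloxy)-2-(1-hydroxyethyl)-6-prenylphenol
Conditions: MeMgBr (3 equiv), THF, −78 to 0 °C; aq. NH4Cl; used crude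
Reagents that add atoms: methylmagnesium bromide, C[Mg]Br
Why: Grignard addition to the aldehyde, after the first equivalent has deprotonated the phenol, should give the secondary benzylic alcohol, whose new carbinol centre forms as a racemate and needs no control because step 9 removes it.

Step 9
Reactants: 18 3,5-bis(allyloxy)-2-(1-hydroxyethyl)-6-prenylphenol
Product: 19 1-[4,6-bis(allyloxy)-2-hydroxy-3-prenylphenyl]ethan-1-one
Conditions: activated MnO2 (15 equiv), CH2Cl2, rt
Reagents that add atoms: none
Why: MnO2 oxidation is selective for the electron-rich benzylic carbinol and the product is stabilised as the hydrogen-bonded ortho-hydroxyaryl ketone, while isolated alkenes and aryl ethers are not oxidised.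

Step 10
Reactants: 20 4-hydroxybenzaldehyde; 4 prenyl bromide
Product: 21 4-hydroxy-3-prenylbenzaldehyde
Conditions: KOH (10 % aq.), rt
Reagents that add atoms: none
Why: Ortho C-alkylation of a phenoxide in water, where hydrogen bonding shields the oxygen, is the known direct entry to this aldehyde, and a modest conversion is expected, with the O-prenyl ether and unchanged 20 removed by base extraction and chromatography.

Step 11
Reactants: 21 4-hydroxy-3-prenylbenzaldehyde
Product: 22 4-(allyloxy)-3-prenylbenzaldehyde
Conditions: allyl bromide, K2CO3, acetone, 50 °C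
Reagents that add atoms: allyl bromide, C=CCBr
Why: Williamson etherification masks the phenol so that the aldehyde is not deactivated as a phenoxide in the aldol step and carries a group that is later removed without acid.

Step 12
Reactants: 19 1-[4,6-bis(allyloxy)-2-hydroxy-3-prenylphenyl]ethan-1-one; 22 4-(allyloxy)-3-prenylbenzaldehyde
Product: 23 (E)-1-[4,6-bis(allyloxy)-2-hydroxy-3-prenylphenyl]-3-[4-(allyloxy)-3-prenylphenyl]prop-2-en-1-one
Conditions: KOH (50 % aq.), EtOH, rt
Reagents that add atoms: none
Why: In this Claisen–Schmidt condensation the enolate of the methyl ketone adds to the non-enolisable aldehyde and E1cB loss of water gives the conjugated enone with the thermodynamically preferred E geometry.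

Step 13
Reactants: 23 (E)-1-[4,6-bis(allyloxy)-2-hydroxy-3-prenylphenyl]-3-[4-(allyloxy)-3-prenylphenyl]prop-2-en-1-one
Product: 25 5,7-bis(allyloxy)-2-[4-(allyloxy)-3-prenylphenyl]-3-hydroxy-8-prenyl-4H-chromen-4-one, via dihydroflavonol 24 (not isolated)
Conditions: H2O2 (30 % aq.), NaOH (aq.), MeOH–THF, 0 °C to rt
Reagents that add atoms: hydrogen peroxide, OO
Why: In the Algar–Flynn–Oyamada reaction the 2'-phenoxide closes ring C by 6-endo attack on the β-carbon while alkaline peroxide oxygenates the α-carbon, giving the racemic trans-dihydroflavonol 24 (both centres transient, trans by enolate equilibration), which further peroxide dehydrogenates to the flavonol; the para-allyloxy group of ring B favours attack at the benzylic β-carbon over the five-membered aurone closure, and the nucleophilic oxidant spares the isolated alkenes.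

Step 14
Reactants: 25 5,7-bis(allyloxy)-2-[4-(allyloxy)-3-prenylphenyl]-3-hydroxy-8-prenyl-4H-chromen-4-one
Product: 26 Broussoflavonol F
Conditions: Pd(PPh3)4 (10 mol %), morpholine (10 equiv), degassed THF, rt to 40 °C
Reagents that add atoms: none
Why: In this Tsuji–Trost deallylation zerovalent palladium ionises each aryl allyl ether to a π-allyl complex and a phenoxide and morpholine captures the allyl group, which frees O5, O7 and O4′ in one neutral operation that cannot touch the C-prenyl groups (no leaving group) or cyclise them onto the neighbouring phenols as acid would.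

**Compound list**

1 | 3-ethoxycyclobut-2-en-1-one | CCOC1=CC(=O)C1 | starting material
2 | 3-(allyloxy)cyclobut-2-en-1-one | C=CCOC1=CC(=O)C1 | intermediate
3 | ethynylmagnesium bromide | C#C[Mg]Br | starting material
4 | prenyl bromide (1-bromo-3-methylbut-2-ene) | CC(C)=CCBr | starting material
5 | 5-methylhex-4-en-1-yne | C#CCC=C(C)C | intermediate
6 | lithium 5-methylhex-4-en-1-yn-1-ide (lithium acetylide) | [Li]C#CCC=C(C)C | intermediate
7 | lithium 5-methylhex-4-en-1-yn-1-olate (lithium ynolate) | [Li]OC#CCC=C(C)C | intermediate
8 | triisopropyl[(5-methylhex-4-en-1-yn-1-yl)oxy]silane | CC(C)=CCC#CO[Si](C(C)C)(C(C)C)C(C)C | intermediate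
9 | 3-(allyloxy)buta-1,3-dien-1-one (2-alkoxyvinylketene) | C=CCOC(=C)C=C=O | intermediate
10 | 4-[1-(allyloxy)vinyl]-2-(3-methylbut-2-en-1-yl)-3-[(triisopropylsilyl)oxy]cyclobut-2-en-1-one (racemic) | O=C1C(CC=C(C)C)=C(O[Si](C(C)C)(C(C)C)C(C)C)C1C(=C)OCC=C | intermediate
11 | (3E)-5-(allyloxy)-2-(3-methylbut-2-en-1-yl)-3-[(triisopropylsilyl)oxy]hexa-1,3,5-trien-1-one | O=C=C(CC=C(C)C)/C(O[Si](C(C)C)(C(C)C)C(C)C)=C\C(=C)OCC=C | intermediate
12 | 5-(allyloxy)-2-(3-methylbut-2-en-1-yl)-3-[(triisopropylsilyl)oxy]cyclohexa-2,4-dien-1-one | O=C1CC(OCC=C)=CC(O[Si](C(C)C)(C(C)C)C(C)C)=C1CC=C(C)C | intermediate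
13 | 5-(allyloxy)-2-(3-methylbut-2-en-1-yl)-3-[(triisopropylsilyl)oxy]phenol | Oc1cc(OCC=C)cc(O[Si](C(C)C)(C(C)C)C(C)C)c1CC=C(C)C | intermediate
14 | [3,5-bis(allyloxy)-2-(3-methylbut-2-en-1-yl)phenoxy]triisopropylsilane | CC(C)=CCc1c(OCC=C)cc(OCC=C)cc1O[Si](C(C)C)(C(C)C)C(C)C | intermediate
15 | 3,5-bis(allyloxy)-2-(3-methylbut-2-en-1-yl)phenol | CC(C)=CCc1c(O)cc(OCC=C)cc1OCC=C | intermediate
16 | 3,5-bis(allyloxy)-2-(hydroxymethyl)-6-(3-methylbut-2-en-1-yl)phenol | CC(C)=CCc1c(O)c(CO)c(OCC=C)cc1OCC=C | intermediate
17 | 4,6-bis(allyloxy)-2-hydroxy-3-(3-methylbut-2-en-1-yl)benzaldehyde | CC(C)=CCc1c(O)c(C=O)c(OCC=C)cc1OCC=C | intermediate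
18 | 3,5-bis(allyloxy)-2-(1-hydroxyethyl)-6-(3-methylbut-2-en-1-yl)phenol (racemic) | CC(C)=CCc1c(O)c(C(C)O)c(OCC=C)cc1OCC=C | intermediate
19 | 1-[4,6-bis(allyloxy)-2-hydroxy-3-(3-methylbut-2-en-1-yl)phenyl]ethan-1-one | CC(C)=CCc1c(O)c(C(C)=O)c(OCC=C)cc1OCC=C | intermediate
20 | 4-hydroxybenzaldehyde | O=Cc1ccc(O)cc1 | starting material
21 | 4-hydroxy-3-(3-methylbut-2-en-1-yl)benzaldehyde | CC(C)=CCc1cc(C=O)ccc1O | intermediate
22 | 4-(allyloxy)-3-(3-methylbut-2-en-1-yl)benzaldehyde | CC(C)=CCc1cc(C=O)ccc1OCC=C | intermediate
23 | (E)-1-[4,6-bis(allyloxy)-2-hydroxy-3-(3-methylbut-2-en-1-yl)phenyl]-3-[4-(allyloxy)-3-(3-methylbut-2-en-1-yl)phenyl]prop-2-en-1-one | CC(C)=CCc1c(O)c(C(=O)/C=C/c2ccc(OCC=C)c(CC=C(C)C)c2)c(OCC=C)cc1OCC=C | intermediate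
24 | rac-(2R,3R)-5,7-bis(allyloxy)-2-[4-(allyloxy)-3-(3-methylbut-2-en-1-yl)phenyl]-3-hydroxy-8-(3-methylbut-2-en-1-yl)chroman-4-one (2,3-trans) | C=CCOc1ccc(cc1CC=C(C)C)[C@@H]2[C@H](C(=O)c3c(OCC=C)cc(OCC=C)c(CC=C(C)C)c3O2)O | intermediate
25 | 5,7-bis(allyloxy)-2-[4-(allyloxy)-3-(3-methylbut-2-en-1-yl)phenyl]-3-hydroxy-8-(3-methylbut-2-en-1-yl)-4H-chromen-4-one | C=CCOc1ccc(cc1CC=C(C)C)-c1oc2c(CC=C(C)C)c(OCC=C)cc(OCC=C)c2c(=O)c1O | intermediate
26 | Broussoflavonol F | CC(C)=CCc1cc(-c2oc3c(CC=C(C)C)c(O)cc(O)c3c(=O)c2O)ccc1O | target

**Count and risks**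

Total: 14 steps. Longest linear sequence: 11 steps (steps 2–9 and 12–14, from ethynylmagnesium bromide).

Steps most likely to fail:

1. Step 4. The donor-stabilised cyclobutenone may open too slowly, so that the temperature must be raised into the range where the allyl enol ether undergoes a [3,3] shift. The vinylketene may also be consumed by dimerisation or by acylating the product phenol before the alkyne captures it. Fallback: ring A is then taken from a preformed phloroglucinol. The fallback sets out from prenyl bromide 4 and commercial 2,4,6-trihydroxyacetophenone. C-Prenylation in cold 10 % aqueous KOH should give 1-[2,4,6-trihydroxy-3-(3-methylbut-2-en-1-yl)phenyl]ethan-1-one F1. Treating this with two equivalents of allyl bromide and K2CO3 in acetone should alkylate the para hydroxyl and the less hindered ortho hydroxyl, leaving free the chelated hydroxyl that lies between the acetyl and prenyl groups. That product is acetophenone 19, where the route is rejoined (steps 12–14 unchanged).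

2. Step 13. The 6'-alkoxy group can divert the cyclisation toward five-membered closure (attack of the phenoxide on the α-carbon), draining material into the aurone series. Fallback: set out from chalcone 23. Capping the 2'-hydroxyl with MOMCl and NaH in DMF at 0 °C gives (E)-1-[4,6-bis(allyloxy)-2-(methoxymethoxy)-3-(3-methylbut-2-en-1-yl)phenyl]-3-[4-(allyloxy)-3-(3-methylbut-2-en-1-yl)phenyl]prop-2-en-1-one F2. Weitz–Scheffer epoxidation (H2O2, NaOH, MeOH–THF, 0 °C), now free of any phenoxide, gives rac-trans-[4,6-bis(allyloxy)-2-(methoxymethoxy)-3-(3-methylbut-2-en-1-yl)phenyl]{3-[4-(allyloxy)-3-(3-methylbut-2-en-1-yl)phenyl]oxiran-2-yl}methanone F3. Brief treatment with catalytic HCl in MeOH at 45 °C removes the acetal, and under acid the freed phenol opens the epoxide at the benzylic carbon in the six-membered mode. This returns to the route at dihydroflavonol 24, which is dehydrogenated to 25 under the alkaline peroxide conditions of step 13.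

3. Step 1. Allyl alcohol may cleave the strained ring by attack at the carbonyl carbon, or the exchange may stop at an inseparable mixture of the two enol ethers. Fallback: set out from 1. Hydrolysis with aqueous HCl gives cyclobutane-1,3-dione F4, which is isolated as its enol. Mitsunobu O-alkylation of this vinylogous acid with allyl alcohol (PPh3, diisopropyl azodicarboxylate, THF, 0 °C) under neutral conditions returns to the route at 2.

**Further compounds**

F1 | step 4 | 1-[2,4,6-trihydroxy-3-(3-methylbut-2-en-1-yl)phenyl]ethan-1-one | CC(=O)c1c(O)cc(O)c(CC=C(C)C)c1O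
F2 | step 13 | (E)-1-[4,6-bis(allyloxy)-2-(methoxymethoxy)-3-(3-methylbut-2-en-1-yl)phenyl]-3-[4-(allyloxy)-3-(3-methylbut-2-en-1-yl)phenyl]prop-2-en-1-one | COCOc1c(CC=C(C)C)c(OCC=C)cc(OCC=C)c1C(=O)/C=C/c1ccc(OCC=C)c(CC=C(C)C)c1
F3 | step 13 | rac-trans-[4,6-bis(allyloxy)-2-(methoxymethoxy)-3-(3-methylbut-2-en-1-yl)phenyl]{3-[4-(allyloxy)-3-(3-methylbut-2-en-1-yl)phenyl]oxiran-2-yl}methanone | COCOc1c(CC=C(C)C)c(OCC=C)cc(OCC=C)c1C(=O)[C@@H]1O[C@H]1c1ccc(OCC=C)c(CC=C(C)C)c1
F4 | step 1 | cyclobutane-1,3-dione | O=C1CC(=O)C1
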